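## Retrosynthetic overview

1. Feature used: the benzylic carbon C7 is para to the free OH of the guaiacyl ring (4-hydroxy-3-methoxyphenyl), so oxidation of the 7-deoxy compound gives a para-quinone methide with C7 as its electrophilic terminus. The primary C9–OH lies 1,3 to C7 across the C8 stereocentre, so one boron atom can bridge O9 and the incoming O7 in a six-membered ring.
2. C7–O (made last): tethered hydration of that quinone methide through a phenylboronic hemiester on O9, then boronate release and debenzylation.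
3. C2–C1' (flavanone to ring B): enantioselective Pd-catalysed conjugate arylation of 5,7-bis(benzyloxy)chromone with an arylboronic acid.
4. C8–O–aryl: Mitsunobu inversion of the (S)-aryllactate obtained from 3-methoxy-L-tyrosine with retention. The guaiacyl phenol is silylated first, because a free para-phenol would compete as nucleophile and as participating neighbouring group.
5. Rings: the chromanone bicycle and both arenes are bought. The only ring closed is the temporary 1,3,2-dioxaborinane (step 11), which is opened again in step 12.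

Key step: step 11

Assumption: the Pd(OCOCF3)2/t-BuPyOx catalyst is taken to attack the chromone from the same face as it attacks simple cyclic enones, so the (R)-ligand is chosen for 2S; if the sense is opposite, the (S)-ligand is used.

## Route

Step 1
Reactants: 1 3-methoxy-L-tyrosine
Product: 4 (S)-2-hydroxy-3-(4-hydroxy-3-methoxyphenyl)propanoic acid, via diazonium carboxylate 2 (not isolated), via alpha-lactone 3 (not isolated)
Conditions: NaNO2 (1.5 equiv, slow addition), 1 M aq. H2SO4, 0 °C to rt
Reagents that add atoms: water, O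
Why: Diazotisation of an α-amino acid: the carboxylate displaces N2 with inversion to the α-lactone and water reopens it at C8 with a second inversion, so the hydroxy acid should form with net retention (S).

Step 2
Reactants: 4 (S)-2-hydroxy-3-(4-hydroxy-3-methoxyphenyl)propanoic acid
Product: 5 methyl (S)-2-hydroxy-3-(4-hydroxy-3-methoxyphenyl)propanoate
Conditions: MeOH, H2SO4 (cat.), reflux
Reagents that add atoms: methanol, CO
Why: Fischer esterification under acid leaves the C8 stereocentre and the phenol untouched and removes the carboxylic acid proton that would interfere with the Mitsunobu step.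

Step 3
Reactants: 5 methyl (S)-2-hydroxy-3-(4-hydroxy-3-methoxyphenyl)propanoate
Product: 6 methyl (S)-3-[4-(tert-butyldimethylsilyloxy)-3-methoxyphenyl]-2-hydroxypropanoate
Conditions: TBSCl (1.05 equiv), imidazole, CH2Cl2, 0 °C
Reagents that add atoms: tert-butyldimethylsilyl chloride, CC(C)(C)[Si](C)(C)Cl
Why: Chemoselective silylation: the unhindered, acidic phenol reacts much faster with TBSCl/imidazole than the hindered, electron-poor secondary α-hydroxy ester, and masking it keeps the para-phenol out of the etherification.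

Step 4
Reactants: 6 methyl (S)-3-[4-(tert-butyldimethylsilyloxy)-3-methoxyphenyl]-2-hydroxypropanoate; 7 4-bromo-2,6-dimethoxyphenol
Product: 8 methyl (R)-2-(4-bromo-2,6-dimethoxyphenoxy)-3-[4-(tert-butyldimethylsilyloxy)-3-methoxyphenyl]propanoate
Conditions: PPh3, DIAD, THF, 0 °C to rt
Reagents that add atoms: none
Why: Mitsunobu etherification of an α-hydroxy ester with a phenol is an SN2 displacement of the oxyphosphonium group with inversion, turning (S)-C8–OH into the C8–OAr arrangement of the target (R by CIP until C7 carries oxygen).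

Step 5
Reactants: 8 methyl (R)-2-(4-bromo-2,6-dimethoxyphenoxy)-3-[4-(tert-butyldimethylsilyloxy)-3-methoxyphenyl]propanoate
Product: 9 (R)-2-(4-bromo-2,6-dimethoxyphenoxy)-3-[4-(tert-butyldimethylsilyloxy)-3-methoxyphenyl]propan-1-ol
Conditions: LiBH4, THF, 0 °C to rt; H2O work-up
Reagents that add atoms: none
Why: Hydride reduction of the activated α-aryloxy ester gives the primary C9 alcohol at low temperature without touching the aryl bromide or the aryl silyl ether and without epimerising C8.

Step 6
Reactants: 9 (R)-2-(4-bromo-2,6-dimethoxyphenoxy)-3-[4-(tert-butyldimethylsilyloxy)-3-methoxyphenyl]propan-1-ol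
Product: 10 aryl bromide bis-silyl ether [(R)-5-bromo-2-{1-(tert-butyldimethylsilyloxy)-3-[4-(tert-butyldimethylsilyloxy)-3-methoxyphenyl]propan-2-yloxy}-1,3-dimethoxybenzene]
Conditions: TBSCl, imidazole, DMF, rt
Reagents that add atoms: tert-butyldimethylsilyl chloride, CC(C)(C)[Si](C)(C)Cl
Why: Standard silylation of the primary alcohol removes the last acidic proton before the organolithium step.

Step 7
Reactants: 10 aryl bromide bis-silyl ether
Product: 13 arylboronic acid bis-silyl ether, via aryllithium 11 (not isolated), via lithium triisopropoxyborate 12 (not isolated)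
Conditions: n-BuLi, THF, −78 °C; B(OiPr)3, −78 to 0 °C; aq. AcOH (pH 5–6)
Reagents that add atoms: triisopropyl borate, CC(C)OB(OC(C)C)OC(C)C; water, O
Why: Bromine–lithium exchange at −78 °C outruns deprotonation or attack at silicon, the aryllithium is trapped by the borate ester, and mildly acidic hydrolysis gives the free boronic acid that the conjugate addition needs, with both silyl ethers kept.

Step 8
Reactants: 14 5,7-dihydroxychromone
Product: 15 5,7-bis(benzyloxy)chromone
Conditions: BnBr (2.5 equiv), K2CO3, DMF, 60 °C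
Reagents that add atoms: benzyl bromide, BrCc1ccccc1
Why: Williamson benzylation of both phenols with a carbonate base, with warming for the hydrogen-bonded 5-OH; the pyranone ring tolerates K2CO3 in DMF.

Step 9
Reactants: 13 arylboronic acid bis-silyl ether; 15 5,7-bis(benzyloxy)chromone (1.5 equiv)
Product: 16 (2S)-5,7-bis(benzyloxy)flavanone bis-silyl ether
Conditions: Pd(OCOCF3)2 (10 mol%), (R)-4-tert-butyl-2-(pyridin-2-yl)-4,5-dihydrooxazole (12 mol%), NH4PF6 (30 mol%), H2O (5 equiv), ClCH2CH2Cl, 60 °C
Reagents that add atoms: none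
Why: Pd-catalysed asymmetric conjugate addition of an arylboronic acid to a chromone: transmetalation gives a cationic aryl complex of divalent palladium, carbopalladation of C2=C3 under control of the pyridine-oxazoline ligand sets C2 as S, and water protonates the palladium enolate; the medium is non-basic, so the flavanone is not ring-opened and the remote C8 centre is unaffected.

Step 10
Reactants: 16 (2S)-5,7-bis(benzyloxy)flavanone bis-silyl ether
Product: 17 7-deoxy precursor [(2S)-5,7-bis(benzyloxy)-2-(4-{[(2R)-1-hydroxy-3-(4-hydroxy-3-methoxyphenyl)propan-2-yl]oxy}-3,5-dimethoxyphenyl)chroman-4-one]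
Conditions: TBAF, AcOH (1:1, 3 equiv each), THF, 0 °C to rt
Reagents that add atoms: none
Why: Fluoride cleaves the aryl and the primary alkyl silyl ether, and the acetic acid buffer suppresses base-induced retro-oxa-Michael opening of the flavanone, which would epimerise C2.

Step 11
Reactants: 17 7-deoxy precursor; 18 phenylboronic acid (1.1 equiv)
Product: 21 cyclic phenylboronate of the (7R,8S)-diol [trans-4,5-disubstituted 2-phenyl-1,3,2-dioxaborinane], via boronic hemiester 19 (not isolated), via quinone methide hemiester 20 (not isolated)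
Conditions: 18, 4 Å MS, CH2Cl2, rt, 1 h; then Ag2O (1.2 equiv), 0.01 M, rt, dark
Reagents that add atoms: none
Why: Proposed new method: the C9–OH condenses with PhB(OH)2 to hemiester 19, Ag2O takes two electrons and two protons from the guaiacyl phenol and C7 to give the para-quinone methide 20, and the boron-bound OH adds to the methide carbon C7 with rearomatisation, forming the C7–O bond. The closest known reactions are the intramolecular oxa-conjugate addition of boronic acid hemiesters of hydroxy enones, the Ag2O oxidation of 4-alkyl-2-methoxyphenols to quinone methides and the addition of water to lignin-type quinone methides; their combination on a quinone methide is new. The 1,3,2-dioxaborinane closes in a 6-exo-trig mode, since oxygen attacks C7 and the C7=C1 π bond lies outside the new ring. C7 is set by the existing C8 centre through a chair transition state in which the quinoid ring and the C8 aryloxy group are both equatorial and C8–H eclipses the methide plane (least 1,3-allylic strain), which gives the trans-4,5-disubstituted ring, that is 7R (erythro), also expected to be the more stable boronate. The step needs facial selectivity at C7 and chemoselectivity against untethered hydration, loss of C8–H to the enol ether, radical coupling at the free ortho position and over-oxidation of the product. These are addressed by intramolecular delivery, molecular sieves, a base-free medium, high dilution and only a slight excess of Ag2O.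

Step 12
Reactants: 21 cyclic phenylboronate of the (7R,8S)-diol
Product: 22 (2S)-5,7-bis(benzyloxy)-2-(4-{[(1R,2S)-1,3-dihydroxy-1-(4-hydroxy-3-methoxyphenyl)propan-2-yl]oxy}-3,5-dimethoxyphenyl)chroman-4-one
Conditions: 2,2-dimethylpropane-1,3-diol (5 equiv), THF, rt
Reagents that add atoms: none
Why: Transesterification of the boronic ester with an excess of a 1,3-diol that forms a more stable gem-dimethyl dioxaborinane frees the C7 and C9 hydroxyls under neutral conditions, so neither the benzylic C7 centre nor C2 is at risk.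

Step 13
Reactants: 22 (2S)-5,7-bis(benzyloxy) diol
Product: 23 target, (2S)-2-(4-{[(1R,2S)-1,3-dihydroxy-1-(4-hydroxy-3-methoxyphenyl)propan-2-yl]oxy}-3,5-dimethoxyphenyl)-5,7-dihydroxychroman-4-one
Conditions: H2 (1 atm), 10% Pd/C, EtOAc, rt, stopped after 2 equiv H2
Reagents that add atoms: none
Why: Catalytic hydrogenolysis of the two aryl benzyl ethers in a neutral aprotic solvent should be faster than cleavage of the benzylic C7–OH or the C2–O1 bond or reduction of the ketone, so the target should form with all three stereocentres intact.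

## Compound list

1 | 3-methoxy-L-tyrosine | COc1cc(C[C@H](N)C(=O)O)ccc1O | starting material
2 | (S)-1-carboxylato-2-(4-hydroxy-3-methoxyphenyl)ethanediazonium (diazonium carboxylate) | COc1cc(C[C@H]([N+]#N)C(=O)[O-])ccc1O | intermediate
3 | (R)-3-(4-hydroxy-3-methoxybenzyl)oxiran-2-one (alpha-lactone) | COc1cc(C[C@H]2OC2=O)ccc1O | intermediate
4 | (S)-2-hydroxy-3-(4-hydroxy-3-methoxyphenyl)propanoic acid | COc1cc(C[C@H](O)C(=O)O)ccc1O | intermediate
5 | methyl (S)-2-hydroxy-3-(4-hydroxy-3-methoxyphenyl)propanoate | COc1cc(C[C@H](O)C(=O)OC)ccc1O | intermediate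
6 | methyl (S)-3-[4-(tert-butyldimethylsilyloxy)-3-methoxyphenyl]-2-hydroxypropanoate | COc1cc(C[C@H](O)C(=O)OC)ccc1O[Si](C)(C)C(C)(C)C | intermediate
7 | 4-bromo-2,6-dimethoxyphenol | COc1cc(Br)cc(OC)c1O | starting material
8 | methyl (R)-2-(4-bromo-2,6-dimethoxyphenoxy)-3-[4-(tert-butyldimethylsilyloxy)-3-methoxyphenyl]propanoate | COc1cc(C[C@H](C(=O)OC)Oc2c(OC)cc(Br)cc2OC)ccc1O[Si](C)(C)C(C)(C)C | intermediate
9 | (R)-2-(4-bromo-2,6-dimethoxyphenoxy)-3-[4-(tert-butyldimethylsilyloxy)-3-methoxyphenyl]propan-1-ol | COc1cc(C[C@H](CO)Oc2c(OC)cc(Br)cc2OC)ccc1O[Si](C)(C)C(C)(C)C | intermediate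
10 | (R)-5-bromo-2-{1-(tert-butyldimethylsilyloxy)-3-[4-(tert-butyldimethylsilyloxy)-3-methoxyphenyl]propan-2-yloxy}-1,3-dimethoxybenzene | COc1cc(C[C@H](CO[Si](C)(C)C(C)(C)C)Oc2c(OC)cc(Br)cc2OC)ccc1O[Si](C)(C)C(C)(C)C | intermediate
11 | aryllithium from 10 (lithium in place of bromine) | COc1cc(C[C@H](CO[Si](C)(C)C(C)(C)C)Oc2c(OC)cc([Li])cc2OC)ccc1O[Si](C)(C)C(C)(C)C | intermediate
12 | lithium triisopropoxy(aryl)borate from 11 | COc1cc(C[C@H](CO[Si](C)(C)C(C)(C)C)Oc2c(OC)cc([B-](OC(C)C)(OC(C)C)OC(C)C)cc2OC)ccc1O[Si](C)(C)C(C)(C)C.[Li+] | intermediate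
13 | (R)-[4-({1-(tert-butyldimethylsilyloxy)-3-[4-(tert-butyldimethylsilyloxy)-3-methoxyphenyl]propan-2-yl}oxy)-3,5-dimethoxyphenyl]boronic acid | COc1cc(C[C@H](CO[Si](C)(C)C(C)(C)C)Oc2c(OC)cc(B(O)O)cc2OC)ccc1O[Si](C)(C)C(C)(C)C | intermediate
14 | 5,7-dihydroxychromone (5,7-dihydroxy-4H-chromen-4-one) | O=c1ccoc2cc(O)cc(O)c12 | starting material
15 | 5,7-bis(benzyloxy)-4H-chromen-4-one | O=c1ccoc2cc(OCc3ccccc3)cc(OCc3ccccc3)c12 | intermediate
16 | (2S)-5,7-bis(benzyloxy)-2-[4-({(2R)-1-(tert-butyldimethylsilyloxy)-3-[4-(tert-butyldimethylsilyloxy)-3-methoxyphenyl]propan-2-yl}oxy)-3,5-dimethoxyphenyl]chroman-4-one | COc1cc(C[C@H](CO[Si](C)(C)C(C)(C)C)Oc2c(OC)cc([C@@H]3CC(=O)c4c(OCc5ccccc5)cc(OCc5ccccc5)cc4O3)cc2OC)ccc1O[Si](C)(C)C(C)(C)C | intermediate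
17 | (2S)-5,7-bis(benzyloxy)-2-(4-{[(2R)-1-hydroxy-3-(4-hydroxy-3-methoxyphenyl)propan-2-yl]oxy}-3,5-dimethoxyphenyl)chroman-4-one | COc1cc(C[C@H](CO)Oc2c(OC)cc([C@@H]3CC(=O)c4c(OCc5ccccc5)cc(OCc5ccccc5)cc4O3)cc2OC)ccc1O | intermediate
18 | phenylboronic acid | OB(O)c1ccccc1 | starting material
19 | O9-[hydroxy(phenyl)boranyl] hemiester of 17 | COc1cc(C[C@H](COB(O)c5ccccc5)Oc2c(OC)cc([C@@H]3CC(=O)c4c(OCc6ccccc6)cc(OCc6ccccc6)cc4O3)cc2OC)ccc1O | intermediate
20 | para-quinone methide of 19 (4-alkylidene-2-methoxycyclohexa-2,5-dienone, exocyclic alkene geometry not fixed) | COC1=CC(=C[C@H](COB(O)c5ccccc5)Oc2c(OC)cc([C@@H]3CC(=O)c4c(OCc6ccccc6)cc(OCc6ccccc6)cc4O3)cc2OC)C=CC1=O | intermediate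
21 | (2S)-5,7-bis(benzyloxy)-2-(4-{[(4R,5S)-4-(4-hydroxy-3-methoxyphenyl)-2-phenyl-1,3,2-dioxaborinan-5-yl]oxy}-3,5-dimethoxyphenyl)chroman-4-one | COc1cc([C@H]5OB(c6ccccc6)OC[C@@H]5Oc2c(OC)cc([C@@H]3CC(=O)c4c(OCc7ccccc7)cc(OCc7ccccc7)cc4O3)cc2OC)ccc1O | intermediate
22 | (2S)-5,7-bis(benzyloxy)-2-(4-{[(1R,2S)-1,3-dihydroxy-1-(4-hydroxy-3-methoxyphenyl)propan-2-yl]oxy}-3,5-dimethoxyphenyl)chroman-4-one | COc1cc([C@@H](O)[C@H](CO)Oc2c(OC)cc([C@@H]3CC(=O)c4c(OCc5ccccc5)cc(OCc5ccccc5)cc4O3)cc2OC)ccc1O | intermediate
23 | (2S)-2-(4-{[(1R,2S)-1,3-dihydroxy-1-(4-hydroxy-3-methoxyphenyl)propan-2-yl]oxy}-3,5-dimethoxyphenyl)-5,7-dihydroxychroman-4-one | COc1cc([C@@H](O)[C@H](CO)Oc2c(OC)cc([C@@H]3CC(=O)c4c(O)cc(O)cc4O3)cc2OC)ccc1O | target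

## Step count and risks

Total steps: 13. Longest linear sequence: 12 (steps 1–7 and 9–13; step 8 is a one-step branch).

**Step 11 (the proposed new method).** Possible failures:
- water or boronic acid adding to the methide without the tether, which erodes facial selectivity at C7;
- tautomerisation of the methide to the enol ether;
- radical coupling at the free ortho position during oxidation;
- further oxidation of the product phenol.

Fallback with known chemistry, setting out from 17 and returning at 22: 17 is oxidised with Ag2O in CH2Cl2 alone to the para-quinone methide F1, and the silver is filtered off. The solution is then stirred with water in dioxane, the known untethered hydration of β-aryl ether quinone methides. This is expected to give 22 together with its threo (7S,8S) isomer F2, which would be separated by chromatography before step 13.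

**Step 9.** Possible failures:
- slow carbopalladation of the electron-rich 5,7-dialkoxychromone, so that protodeboronation and homocoupling consume the boronic acid;
- incomplete catalyst control at C2, giving a C2-epimeric mixture.

Fallback, setting out from 10 and returning at 17 (it replaces steps 7, 9 and 10): bromine–lithium exchange of 10 and quenching with DMF gives aldehyde F3. Claisen–Schmidt condensation with 1-[2,4-bis(benzyloxy)-6-hydroxyphenyl]ethan-1-one F4 (KOH, EtOH; the aryl silyl ether is cleaved here, which does no harm) gives 2'-hydroxychalcone F5. NaOAc in refluxing EtOH closes the pyranone ring by intramolecular oxa-Michael addition to flavanone F6 as a mixture of C2 epimers. TBAF/AcOH then gives 17 and its (2R) epimer F7, to be separated by preparative HPLC on a chiral phase.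

**Step 1.** Possible failure: nitrosation, nitration or oxidative coupling of the electron-rich free phenol ring competing with diazotisation of the amine.

Fallback, setting out from 1 and returning at 4: oxidative deamination of 1 with an L-amino acid deaminase (whole cells, dioxygen) gives (4-hydroxy-3-methoxyphenyl)pyruvic acid F8. An (S)-selective lactate dehydrogenase (NADH recycled with formate dehydrogenase and HCO2Na) reduces it to 4, so C8 is set by the enzyme instead of by double inversion.

## Further compounds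

F1 | step 11 | para-quinone methide of 17 (free C9–OH) | COC1=CC(=C[C@H](CO)Oc2c(OC)cc([C@@H]3CC(=O)c4c(OCc5ccccc5)cc(OCc5ccccc5)cc4O3)cc2OC)C=CC1=O
F2 | step 11 | threo isomer of 22, (2S)-5,7-bis(benzyloxy)-2-(4-{[(1S,2S)-1,3-dihydroxy-1-(4-hydroxy-3-methoxyphenyl)propan-2-yl]oxy}-3,5-dimethoxyphenyl)chroman-4-one | COc1cc([C@H](O)[C@H](CO)Oc2c(OC)cc([C@@H]3CC(=O)c4c(OCc5ccccc5)cc(OCc5ccccc5)cc4O3)cc2OC)ccc1O
F3 | step 9 | (R)-4-({1-(tert-butyldimethylsilyloxy)-3-[4-(tert-butyldimethylsilyloxy)-3-methoxyphenyl]propan-2-yl}oxy)-3,5-dimethoxybenzaldehyde | COc1cc(C[C@H](CO[Si](C)(C)C(C)(C)C)Oc2c(OC)cc(C=O)cc2OC)ccc1O[Si](C)(C)C(C)(C)C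
F4 | step 9 | 1-[2,4-bis(benzyloxy)-6-hydroxyphenyl]ethan-1-one | CC(=O)c1c(O)cc(OCc2ccccc2)cc1OCc1ccccc1
F5 | step 9 | (E)-1-[2,4-bis(benzyloxy)-6-hydroxyphenyl]-3-[4-({(2R)-1-(tert-butyldimethylsilyloxy)-3-(4-hydroxy-3-methoxyphenyl)propan-2-yl}oxy)-3,5-dimethoxyphenyl]prop-2-en-1-one | COc1cc(C[C@H](CO[Si](C)(C)C(C)(C)C)Oc2c(OC)cc(/C=C/C(=O)c3c(O)cc(OCc4ccccc4)cc3OCc3ccccc3)cc2OC)ccc1O
F6 | step 9 | 5,7-bis(benzyloxy)-2-[4-({(2R)-1-(tert-butyldimethylsilyloxy)-3-(4-hydroxy-3-methoxyphenyl)propan-2-yl}oxy)-3,5-dimethoxyphenyl]chroman-4-one, both C2 epimers | COc1cc(C[C@H](CO[Si](C)(C)C(C)(C)C)Oc2c(OC)cc(C3CC(=O)c4c(OCc5ccccc5)cc(OCc5ccccc5)cc4O3)cc2OC)ccc1O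
F7 | step 9 | (2R) epimer of 17 | COc1cc(C[C@H](CO)Oc2c(OC)cc([C@H]3CC(=O)c4c(OCc5ccccc5)cc(OCc5ccccc5)cc4O3)cc2OC)ccc1O
F8 | step 1 | 3-(4-hydroxy-3-methoxyphenyl)-2-oxopropanoic acid | COc1cc(CC(=O)C(=O)O)ccc1O
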